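**Retrosynthetic overview**
- The C3–Br and C2–Br bonds are made last, by electrophilic bromination of 5,6-dibromoindole.
- 5,6-Dibromoindole comes from ethyl 5,6-dibromoindole-2-carboxylate by saponification and decarboxylation.
- The pyrrole ring, the only ring formed, is closed by nitro reduction and condensation of an o-nitrophenylpyruvate (Reissert indole synthesis).
- Key C–C bond (the future C2–C3 bond): crossed Claisen condensation of 4,5-dibromo-2-nitrotoluene with diethyl oxalate.
- The benzene ring is bought; its bromine pattern is fixed beforehand from 3-methyl-4-nitroaniline by ortho-bromination and a Sandmeyer reaction.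

Assumption: the target is achiral (planar, no stereocentre), so no stereocontrol is needed and "single enantiomer" is taken to mean simply 2,3,5,6-tetrabromo-1H-indole.

**Step 1**
Reactants: 1 3-methyl-4-nitroaniline
Product: 2 2-bromo-5-methyl-4-nitroaniline
Conditions: NBS (1.0 equiv), DMF, 0 °C → rt
Reagents that add atoms: N-bromosuccinimide, O=C1CCC(=O)N1Br
Why: Electrophilic aromatic bromination directed ortho to the amino group goes to the unhindered ortho position, which is also para to the methyl and meta to the nitro group.

**Step 2**
Reactants: 2 2-bromo-5-methyl-4-nitroaniline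
Product: 4 1,2-dibromo-4-methyl-5-nitrobenzene (4,5-dibromo-2-nitrotoluene), via arenediazonium bromide 3 (not isolated)
Conditions: NaNO2, 48% aq HBr, 0–5 °C; then CuBr (0.3 equiv), 48% aq HBr, 70 °C
Reagents that add atoms: sodium nitrite, [Na+].[O-]N=O (outer N of 3 only); hydrobromic acid, Br (new Br of 4, counter-ion of 3)
Why: The Sandmeyer reaction replaces the amino group by bromine exactly where the amine stood, so the 4,5-dibromo-2-nitro pattern is unambiguous.

**Step 3**
Reactants: 4 1,2-dibromo-4-methyl-5-nitrobenzene; 5 diethyl oxalate
Product: 7 ethyl 3-(4,5-dibromo-2-nitrophenyl)-2-oxopropanoate, via potassium enolate 6 (not isolated)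
Conditions: KOEt (1.2 equiv), Et2O/EtOH, 0 °C → rt, 24 h; then 1 M HCl
Reagents that add atoms: none
Why: In this intermolecular crossed Claisen condensation (Reissert), ethoxide deprotonates the methyl group ortho to nitro, the carbanion acylates non-enolisable diethyl oxalate, and precipitation of the red potassium enolate 6 drives the equilibrium.

**Step 4**
Reactants: 7 ethyl 3-(4,5-dibromo-2-nitrophenyl)-2-oxopropanoate
Product: 9 ethyl 5,6-dibromo-1H-indole-2-carboxylate, via aminophenylpyruvate 8 (not isolated)
Conditions: Fe powder (6 equiv), AcOH/EtOH, 85 °C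
Reagents that add atoms: none
Why: In this Reissert reductive cyclisation, Fe/AcOH reduces the nitro group without touching the aryl bromides or the ester, and the aniline condenses with the neighbouring ketone and dehydrates to the aromatic indole.

**Step 5**
Reactants: 9 ethyl 5,6-dibromo-1H-indole-2-carboxylate
Product: 11 5,6-dibromo-1H-indole-2-carboxylic acid, via sodium carboxylate 10 (not isolated)
Conditions: NaOH (3 equiv), EtOH/H2O, reflux; then 2 M HCl, 0 °C
Reagents that add atoms: sodium hydroxide, [Na+].[OH-]
Why: Saponification of the unhindered ethyl ester is irreversible, and the aryl bromides and the indole are inert to aqueous hydroxide.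

**Step 6**
Reactants: 11 5,6-dibromo-1H-indole-2-carboxylic acid
Product: 12 5,6-dibromo-1H-indole
Conditions: Cu powder (0.1 equiv), quinoline, 215 °C, N2, 1–2 h
Reagents that add atoms: none
Why: Copper-mediated thermal protodecarboxylation of indole-2-carboxylic acids in quinoline is the classical end of a Reissert sequence and tolerates ring halogens.

**Step 7**
Reactants: 12 5,6-dibromo-1H-indole
Product: 14 2,3,5,6-tetrabromo-1H-indole, via 3,5,6-tribromoindole 13 (not isolated)
Conditions: NBS (1.05 equiv), dry THF, −78 → 0 °C; then NBS (1.1 equiv), rt, dark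
Reagents that add atoms: N-bromosuccinimide, O=C1CCC(=O)N1Br
Why: Electrophilic aromatic substitution takes the most nucleophilic C3 first and then C2 of the 3-bromoindole, while C4 and C7 are deactivated by the adjacent bromines so the reaction stops at the tetrabromide.

**Compound list**
1 | 3-methyl-4-nitroaniline | Cc1cc(N)ccc1[N+](=O)[O-] | starting material
2 | 2-bromo-5-methyl-4-nitroaniline | Cc1cc(N)c(Br)cc1[N+](=O)[O-] | intermediate
3 | 2-bromo-5-methyl-4-nitrobenzenediazonium bromide | Cc1cc([N+]#N)c(Br)cc1[N+](=O)[O-].[Br-] | intermediate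
4 | 1,2-dibromo-4-methyl-5-nitrobenzene (4,5-dibromo-2-nitrotoluene) | Cc1cc(Br)c(Br)cc1[N+](=O)[O-] | intermediate
5 | diethyl oxalate | CCOC(=O)C(=O)OCC | starting material
6 | potassium (Z)-3-(4,5-dibromo-2-nitrophenyl)-1-ethoxy-1-oxoprop-2-en-2-olate | CCOC(=O)/C([O-])=C/c1cc(Br)c(Br)cc1[N+](=O)[O-].[K+] | intermediate
7 | ethyl 3-(4,5-dibromo-2-nitrophenyl)-2-oxopropanoate | CCOC(=O)C(=O)Cc1cc(Br)c(Br)cc1[N+](=O)[O-] | intermediate
8 | ethyl 3-(2-amino-4,5-dibromophenyl)-2-oxopropanoate | CCOC(=O)C(=O)Cc1cc(Br)c(Br)cc1N | intermediate
9 | ethyl 5,6-dibromo-1H-indole-2-carboxylate | CCOC(=O)c1cc2cc(Br)c(Br)cc2[nH]1 | intermediate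
10 | sodium 5,6-dibromo-1H-indole-2-carboxylate | [Na+].[O-]C(=O)c1cc2cc(Br)c(Br)cc2[nH]1 | intermediate
11 | 5,6-dibromo-1H-indole-2-carboxylic acid | OC(=O)c1cc2cc(Br)c(Br)cc2[nH]1 | intermediate
12 | 5,6-dibromo-1H-indole | Brc1cc2cc[nH]c2cc1Br | intermediate
13 | 3,5,6-tribromo-1H-indole | Brc1cc2c(Br)c[nH]c2cc1Br | intermediate
14 | 2,3,5,6-tetrabromo-1H-indole | Brc1cc2[nH]c(Br)c(Br)c2cc1Br | target

**Step count and risks**
Total steps: 7. Longest linear sequence: 7 steps (1 → 14).

The three steps most likely to fail:

Step 3 (Claisen condensation). Ethoxide can displace the bromine para to the nitro group, and the condensation is reversible if the enolate salt does not precipitate. The fallback sets out from 4. Heating 4 with N,N-dimethylformamide dimethyl acetal in DMF at 110 °C condenses the same benzylic carbanion with a one-carbon formyl equivalent and gives (E)-2-(4,5-dibromo-2-nitrophenyl)-N,N-dimethylethen-1-amine F1. Reduction of this enamine with Fe powder in AcOH at 80 °C closes the pyrrole ring directly, and the route is rejoined at 12 without the ester and decarboxylation stages.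

Step 6 (thermal decarboxylation). At 215 °C with copper, tarring or partial loss of aryl bromine is possible. The fallback sets out from 11 and avoids protodecarboxylation altogether. Treating 11 with NBS (1.05 equiv) in DMF at 0 °C brominates C3 to give 3,5,6-tribromo-1H-indole-2-carboxylic acid F2. A second equivalent of NBS at rt then effects ipso-bromodecarboxylation at C2, and the fallback comes back to the route at 14.

Step 7 (double bromination). The second bromination, at C2 of an electron-poor 3-bromoindole, may stall, or NBS with traces of water may give oxindole-type oxidation products. The fallback sets out from 12 and introduces the C2 bromine by directed metalation instead of electrophilic substitution. Boc2O with catalytic DMAP in MeCN gives tert-butyl 5,6-dibromo-1H-indole-1-carboxylate F3. C2-deprotonation with LiN(iPr)2 in THF at −78 °C and a quench with 1,2-dibromo-1,1,2,2-tetrachloroethane gives tert-butyl 2,5,6-tribromo-1H-indole-1-carboxylate F4. K2CO3 in MeOH at rt removes the carbamate to give 2,5,6-tribromo-1H-indole F5. One equivalent of NBS in DMF at 0 °C then brominates the free C3 position, and the fallback comes back to the route at 14.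

**Further compounds**
F1 | step 3 | (E)-2-(4,5-dibromo-2-nitrophenyl)-N,N-dimethylethen-1-amine | CN(C)/C=C/c1cc(Br)c(Br)cc1[N+](=O)[O-]
F2 | step 6 | 3,5,6-tribromo-1H-indole-2-carboxylic acid | OC(=O)c1[nH]c2cc(Br)c(Br)cc2c1Br
F3 | step 7 | tert-butyl 5,6-dibromo-1H-indole-1-carboxylate | CC(C)(C)OC(=O)n1ccc2cc(Br)c(Br)cc21
F4 | step 7 | tert-butyl 2,5,6-tribromo-1H-indole-1-carboxylate | CC(C)(C)OC(=O)n1c(Br)cc2cc(Br)c(Br)cc21
F5 | step 7 | 2,5,6-tribromo-1H-indole | Brc1cc2cc(Br)c(Br)cc2[nH]1
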